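## Retrosynthetic overview

- The strategy rests on ring C (O1, C2, C3, C4, C4a, C8a): cutting O1–C2 and C3–C4 leaves C4 as the cationic carbon of a ring A ortho-hydroxybenzaldehyde dimethyl acetal (an O-methylated ortho-quinone methide), and C2–C3 as the vinyl group of a ring B styrene.
- The [4+2] delivers C4 as a methyl ether at the alcohol oxidation level; solvolysis, oxidation to the C4 ketone and MOM removal finish the flavanone.
- Ring A piece: the C8–CH2 bond comes from a Negishi coupling of an aryl iodide with (S)-lavandulylzinc iodide; the lavandulyl centre comes from a deconjugative Evans alkylation of a senecioyl imide with prenyl bromide.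
- Ring B piece: 2,4-dihydroxybenzaldehyde is brominated at C5, methoxylated, MOM-protected and methylenated.
- Ring order: rings A and B are bought as arenes; ring C is the only ring formed, in the key step.

Key step: step 15

Assumption: which antipode of the acid catalyst favours (2S) with this pair cannot be predicted, so both are to be screened first; the route is written with whichever forms 24.
Abbreviation: lavandulyl = 5-methyl-2-(prop-1-en-2-yl)hex-4-en-1-yl; the target carries it with the (2R) configuration, which corresponds in space to (S)-lavandulol.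

## Route

Step 1
Reactants: 1 (4S)-4-benzyl-1,3-oxazolidin-2-one; 2 3-methylbut-2-enoyl chloride
Product: 4 (4S)-4-benzyl-3-(3-methylbut-2-enoyl)-1,3-oxazolidin-2-one, via lithium oxazolidinide 3 (not isolated)
Conditions: n-BuLi, THF, −78 °C; then 2, −78 → 0 °C
Reagents that add atoms: none
Why: N-acylation of the lithiated Evans auxiliary by the acid chloride is fast at −78 °C, where the enoyl chloride does not deconjugate.

Step 2
Reactants: 4; 5 prenyl bromide (1-bromo-3-methylbut-2-ene)
Product: 7 (4S)-4-benzyl-3-[(2S)-5-methyl-2-(prop-1-en-2-yl)hex-4-enoyl]-1,3-oxazolidin-2-one, via sodium (Z)-dienolate 6 (not isolated)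
Conditions: NaN(SiMe3)2, THF, −78 °C; then 5, −78 → −40 °C
Reagents that add atoms: none
Why: Evans alkylation in its deconjugative form, in which γ-deprotonation gives the chelated (Z)-dienolate that is alkylated at the α-carbon on the face away from the benzyl group, so the new centre should be (S) and the double bond ends up as the isopropenyl group.

Step 3
Reactants: 7
Product: 8 (2S)-5-methyl-2-(prop-1-en-2-yl)hex-4-en-1-ol [(S)-lavandulol]
Conditions: LiBH4, H2O (1 equiv), Et2O, 0 °C
Reagents that add atoms: none
Why: Reductive cleavage of the imide by LiBH4 attacks the exocyclic carbonyl and is not basic enough to epimerise the α-centre or to bring the alkene into conjugation, and the auxiliary is recovered.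

Step 4
Reactants: 8
Product: 9 (3S)-3-(iodomethyl)-2,6-dimethylhepta-1,5-diene [(S)-lavandulyl iodide]
Conditions: PPh3, I2, imidazole, CH2Cl2, 0 °C → rt
Reagents that add atoms: iodine, II
Why: Appel-type iodination displaces the activated primary oxygen by iodide (SN2) without touching the adjacent stereocentre or the alkenes.

Step 5
Reactants: 10 2,4,6-trihydroxybenzaldehyde
Product: 11 2-hydroxy-4,6-bis(methoxymethoxy)benzaldehyde
Conditions: MOMCl (2.2 equiv), i-Pr2NEt, CH2Cl2, 0 °C → rt
Reagents that add atoms: chloromethyl methyl ether, COCCl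
Why: Williamson-type O-alkylation under amine base protects the two non-chelated phenols and leaves the OH that is hydrogen-bonded to the aldehyde free.

Step 6
Reactants: 11
Product: 12 2-hydroxy-3-iodo-4,6-bis(methoxymethoxy)benzaldehyde
Conditions: N-iodosuccinimide (1.0 equiv), DMF, 0 °C → rt, dark
Reagents that add atoms: N-iodosuccinimide, O=C1CCC(=O)N1I
Why: Electrophilic aromatic iodination should go to C3, ortho to the free phenol and flanked by only one MOM ether, in preference to C5 between two MOM ethers, which places iodine on the carbon that becomes C8.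

Step 7
Reactants: 12
Product: 13 2-formyl-6-iodo-3,5-bis(methoxymethoxy)phenyl acetate
Conditions: Ac2O, Et3N, DMAP (5 mol%), CH2Cl2, 0 °C → rt
Reagents that add atoms: acetic anhydride, CC(=O)OC(C)=O
Why: DMAP-catalysed acylation masks the acidic phenol, which would otherwise protonate the organozinc reagent and make the later acetal too labile to purify, and the ester can be removed by base without harm to acetal or MOM ethers.

Step 8
Reactants: 9; 13
Product: 15 2-formyl-3,5-bis(methoxymethoxy)-6-[(2R)-5-methyl-2-(prop-1-en-2-yl)hex-4-en-1-yl]phenyl acetate, via lavandulylzinc iodide 14 (not isolated)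
Conditions: 9, Zn dust (activated with BrCH2CH2Br and Me3SiCl), LiCl, THF, 35 °C; then 13, Pd(OAc)2 (3 mol%), SPhos (6 mol%), THF, rt → 45 °C
Reagents that add atoms: none
Why: Negishi coupling in which zinc inserts into the primary C–I bond and the alkylzinc iodide transmetalates to the arylpalladium iodide; the bulky biarylphosphine permits oxidative addition at the doubly ortho-substituted iodide and makes reductive elimination faster than β-hydride loss, so the neighbouring stereocentre is carried through, and acetate, aldehyde and MOM ethers are tolerated.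

Step 9
Reactants: 15
Product: 16 2-(dimethoxymethyl)-3,5-bis(methoxymethoxy)-6-[(2R)-5-methyl-2-(prop-1-en-2-yl)hex-4-en-1-yl]phenyl acetate
Conditions: HC(OMe)3 (5 equiv), PPTS (5 mol%), MeOH, 0 °C → rt; Et3N quench
Reagents that add atoms: trimethyl orthoformate, COC(OC)OC; methanol, CO
Why: Acid-catalysed acetalisation is driven by the orthoformate as water scavenger, the catalytic pyridinium salt at room temperature should spare the aryl MOM ethers and the alkenes, and any acetate lost here converges in the next step.

Step 10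
Reactants: 16
Product: 17 2-(dimethoxymethyl)-3,5-bis(methoxymethoxy)-6-[(2R)-5-methyl-2-(prop-1-en-2-yl)hex-4-en-1-yl]phenol
Conditions: K2CO3 (0.2 equiv), MeOH, 0 °C; pH 8 buffer work-up; crude product used at once
Reagents that add atoms: none
Why: Base-catalysed transesterification of the aryl acetate frees the phenol under conditions to which the acetal is inert, so the acid-labile ortho-hydroxy acetal does not meet acid before the key step.

Step 11
Reactants: 18 2,4-dihydroxybenzaldehyde
Product: 19 5-bromo-2,4-dihydroxybenzaldehyde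
Conditions: Br2 (1.0 equiv), AcOH, rt
Reagents that add atoms: bromine, BrBr
Why: Electrophilic aromatic bromination goes to C5, para to the 2-OH and ortho to the 4-OH, because C3 between the two hydroxyls is more hindered.

Step 12
Reactants: 19
Product: 20 2,4-dihydroxy-5-methoxybenzaldehyde
Conditions: NaOMe (6 equiv), CuCl (0.3 equiv), DMF–MeOH, 110 °C; then aq. HCl
Reagents that add atoms: sodium methoxide, C[O-].[Na+]
Why: Ullmann-type copper-catalysed methoxylation of the aryl bromide, the exchange that turns 5-bromovanillin into syringaldehyde, with the aldehyde deactivated toward methoxide as its bis-phenoxide.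

Step 13
Reactants: 20
Product: 21 5-methoxy-2,4-bis(methoxymethoxy)benzaldehyde
Conditions: MOMCl (3 equiv), K2CO3 (4 equiv), acetone, reflux
Reagents that add atoms: chloromethyl methyl ether, COCCl
Why: Williamson etherification with carbonate in refluxing acetone is forcing enough to alkylate the chelated 2-OH as well as the 4-OH.

Step 14
Reactants: 21
Product: 22 1-ethenyl-5-methoxy-2,4-bis(methoxymethoxy)benzene
Conditions: Ph3PCH3Br, KOt-Bu, THF, 0 °C → rt
Reagents that add atoms: methyltriphenylphosphonium bromide, C[P+](c1ccccc1)(c1ccccc1)c1ccccc1.[Br-]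
Why: Wittig methylenation of the aryl aldehyde with the non-stabilised ylide leaves the MOM ethers untouched, and the electron-rich styrene is kept cold and acid-free until use.

Step 15
Reactants: 17; 22
Product: 24 (2S,4S)-4-methoxy-2-[5-methoxy-2,4-bis(methoxymethoxy)phenyl]-5,7-bis(methoxymethoxy)-8-[(2R)-5-methyl-2-(prop-1-en-2-yl)hex-4-en-1-yl]chromane (2,4-cis), via ortho-quinone methide oxocarbenium ion 23 (not isolated)
Conditions: 3,3'-bis(2,4,6-triisopropylphenyl)-1,1'-binaphthyl-2,2'-diyl N-triflylphosphoramide (10 mol%) as the single enantiomer that leads to (2S,4S)-24, 5 Å MS, toluene, −60 → −40 °C, slow addition of 22 (1.5 equiv); Et3N quench at −40 °C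
Reagents that add atoms: none
Why: Proposed new method: the acid protonates an acetal oxygen of 17, methanol leaves, and oxocarbenium ion 23 (the O-methylated ortho-quinone methide of ring A, stabilised by the two MOM-ether oxygens) stays paired with the chiral phosphoramide anion, which also holds the ring A phenol O–H by a hydrogen bond; the terminal CH2 of styrene 22 attacks the cationic carbon (C3–C4 bond) and the phenol oxygen closes on the developing benzylic cation (O1–C2 bond) in a polar, asynchronous inverse-demand [4+2]. The closest known reactions are the achiral acid-promoted [4+2] of styrenes with salicylaldehyde acetals, which gives 2,4-cis-4-alkoxyflavans, and chiral phosphoric acid-type catalysis of [4+2] reactions of ortho-quinone methides with electron-rich styrenes and with tethered alkenes; new here is catalyst control in the intermolecular, acetal-derived case. Ring C closes as a six-membered ring, its second bond forming by O1 attack on the benzylic cation (6-exo-trig in the quinoid description of that cation). C4 is set by the face of the oxocarbenium ion that the anion leaves open, and C2 follows from C4 through the endo arrangement that puts aryl and OMe cis, so the catalyst antipode, not the remote lavandulyl centre, decides (2S). Regiochemistry is secured by polarity, since the β-carbon of the 2,4-dialkoxystyrene is the nucleophile and its α-carbon carries the cation. The step needs facial and cis selectivity (the 2,4-trans isomer carries the opposite C2 and is removed by chromatography before C4 is erased), closure through the free phenol and not the flanking MOM oxygen (favoured by the hydrogen bond to the anion), and suppression of styrene self-addition and of cycloreversion (slow addition, low temperature, sieves to take up methanol, cold quench).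

Step 16
Reactants: 24
Product: 25 (2S)-2-[5-methoxy-2,4-bis(methoxymethoxy)phenyl]-5,7-bis(methoxymethoxy)-8-[(2R)-5-methyl-2-(prop-1-en-2-yl)hex-4-en-1-yl]chroman-4-ol (mixture of C4 epimers)
Conditions: PPTS (0.2 equiv), acetone–H2O (4:1), 0 °C → rt; NaHCO3 quench
Reagents that add atoms: water, O
Why: SN1 solvolysis of the C4 methyl ether, a 2,4,6-trioxygenated benzylic ether that ionises under acid too mild to cleave MOM ethers, with capture by the large excess of water and no change at C2.

Step 17
Reactants: 25
Product: 26 (2S)-2-[5-methoxy-2,4-bis(methoxymethoxy)phenyl]-5,7-bis(methoxymethoxy)-8-[(2R)-5-methyl-2-(prop-1-en-2-yl)hex-4-en-1-yl]chroman-4-one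
Conditions: Dess–Martin periodinane (1.5 equiv), NaHCO3, CH2Cl2, 0 °C → rt
Reagents that add atoms: none
Why: Dess–Martin oxidation converts both C4 epimers into the same ketone under buffered, non-basic conditions that neither open the flavanone at C2 nor cleave the MOM ethers.

Step 18
Reactants: 26
Product: 27 (2S)-2-(2,4-dihydroxy-5-methoxyphenyl)-5,7-dihydroxy-8-[(2R)-5-methyl-2-(prop-1-en-2-yl)hex-4-en-1-yl]-2,3-dihydro-4H-chromen-4-one (CNP0323048.1)
Conditions: 3 M aq. HCl–MeOH (1:5), 35 °C, monitored; NaHCO3 to pH 6
Reagents that add atoms: none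
Why: Acid-catalysed acetal methanolysis removes the four MOM groups at a temperature low enough that the lavandulyl alkenes are not protonated, and the flavanone C2 centre is configurationally stable in acid because ring opening to the chalcone needs base.

## Compound list

1 | (4S)-4-benzyl-1,3-oxazolidin-2-one | O=C1N[C@@H](Cc2ccccc2)CO1 | starting material
2 | 3-methylbut-2-enoyl chloride | CC(C)=CC(=O)Cl | starting material
3 | lithium (4S)-4-benzyl-2-oxo-1,3-oxazolidin-3-ide | [Li]N1[C@@H](Cc2ccccc2)COC1=O | intermediate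
4 | (4S)-4-benzyl-3-(3-methylbut-2-enoyl)-1,3-oxazolidin-2-one | CC(C)=CC(=O)N1[C@@H](Cc2ccccc2)COC1=O | intermediate
5 | prenyl bromide (1-bromo-3-methylbut-2-ene) | CC(C)=CCBr | starting material
6 | sodium (1Z)-1-[(4S)-4-benzyl-2-oxo-1,3-oxazolidin-3-yl]-3-methylbuta-1,3-dien-1-olate | C=C(C)/C=C(\[O-])N1[C@@H](Cc2ccccc2)COC1=O.[Na+] | intermediate
7 | (4S)-4-benzyl-3-[(2S)-5-methyl-2-(prop-1-en-2-yl)hex-4-enoyl]-1,3-oxazolidin-2-one | C=C(C)[C@H](CC=C(C)C)C(=O)N1[C@@H](Cc2ccccc2)COC1=O | intermediate
8 | (2S)-5-methyl-2-(prop-1-en-2-yl)hex-4-en-1-ol, (S)-lavandulol | C=C(C)[C@H](CC=C(C)C)CO | intermediate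
9 | (3S)-3-(iodomethyl)-2,6-dimethylhepta-1,5-diene, (S)-lavandulyl iodide | C=C(C)[C@H](CC=C(C)C)CI | intermediate
10 | 2,4,6-trihydroxybenzaldehyde | O=Cc1c(O)cc(O)cc1O | starting material
11 | 2-hydroxy-4,6-bis(methoxymethoxy)benzaldehyde | O=Cc1c(O)cc(OCOC)cc1OCOC | intermediate
12 | 2-hydroxy-3-iodo-4,6-bis(methoxymethoxy)benzaldehyde | O=Cc1c(O)c(I)c(OCOC)cc1OCOC | intermediate
13 | 2-formyl-6-iodo-3,5-bis(methoxymethoxy)phenyl acetate | CC(=O)Oc1c(I)c(OCOC)cc(OCOC)c1C=O | intermediate
14 | [(2S)-5-methyl-2-(prop-1-en-2-yl)hex-4-en-1-yl]zinc iodide | C=C(C)[C@H](CC=C(C)C)C[Zn]I | intermediate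
15 | 2-formyl-3,5-bis(methoxymethoxy)-6-[(2R)-5-methyl-2-(prop-1-en-2-yl)hex-4-en-1-yl]phenyl acetate | C=C(C)[C@H](CC=C(C)C)Cc1c(OC(C)=O)c(C=O)c(OCOC)cc1OCOC | intermediate
16 | 2-(dimethoxymethyl)-3,5-bis(methoxymethoxy)-6-[(2R)-5-methyl-2-(prop-1-en-2-yl)hex-4-en-1-yl]phenyl acetate | C=C(C)[C@H](CC=C(C)C)Cc1c(OC(C)=O)c(C(OC)OC)c(OCOC)cc1OCOC | intermediate
17 | 2-(dimethoxymethyl)-3,5-bis(methoxymethoxy)-6-[(2R)-5-methyl-2-(prop-1-en-2-yl)hex-4-en-1-yl]phenol | C=C(C)[C@H](CC=C(C)C)Cc1c(O)c(C(OC)OC)c(OCOC)cc1OCOC | intermediate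
18 | 2,4-dihydroxybenzaldehyde | O=Cc1ccc(O)cc1O | starting material
19 | 5-bromo-2,4-dihydroxybenzaldehyde | O=Cc1cc(Br)c(O)cc1O | intermediate
20 | 2,4-dihydroxy-5-methoxybenzaldehyde | COc1cc(C=O)c(O)cc1O | intermediate
21 | 5-methoxy-2,4-bis(methoxymethoxy)benzaldehyde | COc1cc(C=O)c(OCOC)cc1OCOC | intermediate
22 | 1-ethenyl-5-methoxy-2,4-bis(methoxymethoxy)benzene | C=Cc1cc(OC)c(OCOC)cc1OCOC | intermediate
23 | ortho-quinone methide oxocarbenium ion of 17 (cation shown, paired with the phosphoramide anion) | C=C(C)[C@H](CC=C(C)C)Cc1c(O)c(C=[O+]C)c(OCOC)cc1OCOC | intermediate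
24 | (2S,4S)-4-methoxy-2-[5-methoxy-2,4-bis(methoxymethoxy)phenyl]-5,7-bis(methoxymethoxy)-8-[(2R)-5-methyl-2-(prop-1-en-2-yl)hex-4-en-1-yl]chromane | C=C(C)[C@H](CC=C(C)C)Cc1c(OCOC)cc(OCOC)c2c1O[C@H](c1cc(OC)c(OCOC)cc1OCOC)C[C@@H]2OC | intermediate
25 | (2S)-2-[5-methoxy-2,4-bis(methoxymethoxy)phenyl]-5,7-bis(methoxymethoxy)-8-[(2R)-5-methyl-2-(prop-1-en-2-yl)hex-4-en-1-yl]chroman-4-ol, both C4 epimers (C4 left undefined) | C=C(C)[C@H](CC=C(C)C)Cc1c(OCOC)cc(OCOC)c2c1O[C@H](c1cc(OC)c(OCOC)cc1OCOC)CC2O | intermediate
26 | (2S)-2-[5-methoxy-2,4-bis(methoxymethoxy)phenyl]-5,7-bis(methoxymethoxy)-8-[(2R)-5-methyl-2-(prop-1-en-2-yl)hex-4-en-1-yl]chroman-4-one | C=C(C)[C@H](CC=C(C)C)Cc1c(OCOC)cc(OCOC)c2c1O[C@H](c1cc(OC)c(OCOC)cc1OCOC)CC2=O | intermediate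
27 | (2S)-2-(2,4-dihydroxy-5-methoxyphenyl)-5,7-dihydroxy-8-[(2R)-5-methyl-2-(prop-1-en-2-yl)hex-4-en-1-yl]-2,3-dihydro-4H-chromen-4-one | C=C(C)[C@H](CC=C(C)C)Cc1c(O)cc(O)c2c1O[C@H](c1cc(OC)c(O)cc1O)CC2=O | target

## Step count and risks

Total steps: 18.
Longest linear sequence: 11 steps (steps 1–4, 8–10, 15–18).

Steps most likely to fail:

1. Step 15. The catalyst may give poor facial selectivity at the oxocarbenium ion, so that the C2 epimers form in similar amounts; acid-induced self-addition of the styrene or cycloreversion of the product may also erode material or stereochemical purity. The fallback uses known chemistry, sets out from 15 and 21, and returns at 26. Acetate 15 is treated with excess MeMgBr (THF, −78 → 0 °C), which adds to the aldehyde and cleaves the acetate, giving 2-(1-hydroxyethyl)-3,5-bis(methoxymethoxy)-6-[(2R)-5-methyl-2-(prop-1-en-2-yl)hex-4-en-1-yl]phenol F1. MnO2 (CH2Cl2, rt) oxidises the benzylic alcohol to 1-{2-hydroxy-4,6-bis(methoxymethoxy)-3-[(2R)-5-methyl-2-(prop-1-en-2-yl)hex-4-en-1-yl]phenyl}ethan-1-one F2. Claisen–Schmidt condensation with aldehyde 21 (KOH, EtOH–H2O, rt) gives (2E)-1-{2-hydroxy-4,6-bis(methoxymethoxy)-3-[(2R)-5-methyl-2-(prop-1-en-2-yl)hex-4-en-1-yl]phenyl}-3-[5-methoxy-2,4-bis(methoxymethoxy)phenyl]prop-2-en-1-one F3. Oxa-Michael cyclisation (NaOAc, EtOH, reflux) then closes ring C to both C2 epimers, which are diastereomers because of the lavandulyl centre. Compound 26 is separated by preparative HPLC from (2R)-2-[5-methoxy-2,4-bis(methoxymethoxy)phenyl]-5,7-bis(methoxymethoxy)-8-[(2R)-5-methyl-2-(prop-1-en-2-yl)hex-4-en-1-yl]chroman-4-one F4, which is put back into the same equilibration.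

2. Step 16. The C4 cation may lose the C3 proton instead of taking up water, giving elimination to the flav-3-ene, or prolonged acid may open the O1–C2 bond and epimerise C2. The fallback sets out from 24 and returns at 26 and makes no compound outside the list (F0). It replaces solvolysis plus alcohol oxidation by one oxidative step: DDQ (1.2 equiv) in CH2Cl2–pH 7 buffer at 0 °C abstracts hydride from C4, the carbon activated by both the methoxy group and the trioxygenated ring A, and water collapses the resulting oxocarbenium ion directly to ketone 26.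

3. Step 18. Once the 7-OH is free, protonation of the isopropenyl or prenyl alkene may lead to cyclisation onto that phenol or to addition of methanol or HCl, and incomplete cleavage of the less activated MOM ethers may force harsher conditions. The fallback sets out from 26 and returns at 27 and avoids free Brønsted acid. Me3SiOTf with 2,2'-bipyridyl (CH2Cl2, 0 °C → rt) exchanges the aryl MOM ethers for silyl ethers to give (2S)-2-[5-methoxy-2,4-bis(trimethylsilyloxy)phenyl]-5,7-bis(trimethylsilyloxy)-8-[(2R)-5-methyl-2-(prop-1-en-2-yl)hex-4-en-1-yl]chroman-4-one F5. The silyl ethers are then hydrolysed with water in THF at neutral pH to give 27.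

## Further compounds

F1 | step 15 | 2-(1-hydroxyethyl)-3,5-bis(methoxymethoxy)-6-[(2R)-5-methyl-2-(prop-1-en-2-yl)hex-4-en-1-yl]phenol (carbinol epimers) | C=C(C)[C@H](CC=C(C)C)Cc1c(O)c(C(C)O)c(OCOC)cc1OCOC
F2 | step 15 | 1-{2-hydroxy-4,6-bis(methoxymethoxy)-3-[(2R)-5-methyl-2-(prop-1-en-2-yl)hex-4-en-1-yl]phenyl}ethan-1-one | C=C(C)[C@H](CC=C(C)C)Cc1c(O)c(C(C)=O)c(OCOC)cc1OCOC
F3 | step 15 | (2E)-1-{2-hydroxy-4,6-bis(methoxymethoxy)-3-[(2R)-5-methyl-2-(prop-1-en-2-yl)hex-4-en-1-yl]phenyl}-3-[5-methoxy-2,4-bis(methoxymethoxy)phenyl]prop-2-en-1-one | C=C(C)[C@H](CC=C(C)C)Cc1c(O)c(C(=O)/C=C/c2cc(OC)c(OCOC)cc2OCOC)c(OCOC)cc1OCOC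
F4 | step 15 | (2R)-2-[5-methoxy-2,4-bis(methoxymethoxy)phenyl]-5,7-bis(methoxymethoxy)-8-[(2R)-5-methyl-2-(prop-1-en-2-yl)hex-4-en-1-yl]chroman-4-one | C=C(C)[C@H](CC=C(C)C)Cc1c(OCOC)cc(OCOC)c2c1O[C@@H](c1cc(OC)c(OCOC)cc1OCOC)CC2=O
F0 | step 16 | none | none
F5 | step 18 | (2S)-2-[5-methoxy-2,4-bis(trimethylsilyloxy)phenyl]-5,7-bis(trimethylsilyloxy)-8-[(2R)-5-methyl-2-(prop-1-en-2-yl)hex-4-en-1-yl]chroman-4-one | C=C(C)[C@H](CC=C(C)C)Cc1c(O[Si](C)(C)C)cc(O[Si](C)(C)C)c2c1O[C@H](c1cc(OC)c(O[Si](C)(C)C)cc1O[Si](C)(C)C)CC2=O
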